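**Remarks on the chemistry.** (−)-Epiafzelechin (1) is taken as a purchasable natural product; it supplies both rings and both stereocentres of the lower flavan-3-ol unit. Flavan numbering is used throughout: "upper" is the 7,4'-dihydroxyflavan unit, "lower" is the epiafzelechin unit, which is linked through its C6. ArL = (2R,3R)-3,5,7-tris(benzyloxy)-2-[4-(benzyloxy)phenyl]-8-bromochroman-6-yl. In step 6 the chiral diene is specified by the face it must attack (Re at C-β), because the descriptor-to-face mapping of such ligands depends on the substrate.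

## Retrosynthetic overview

1. Target 22 ⇐ chroman 21 by one global hydrogenolysis (five OBn, one C8–Br blocking group). The lower A/C/B rings are never opened.
2. 21 ⇐ open-chain 1,3,3-triarylpropanol 17 by closing the upper pyran ring last, through the aryl O1–C8a bond (oxidative dearomatisation / oxa-Michael / rearomatisation cascade).
3. Enabling feature: in the upper A ring the C7 hydroxyl is para to C4a. Oxidising that phenol at C4a makes C8a (meta to C7–OH, ortho to C4a) the β-carbon of a cyclohexa-2,5-dienone, three carbons away from the C2 oxygen.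
4. 17 ⇐ enone 11: upper C4 by Rh-catalysed asymmetric aryl 1,4-addition, upper C2 by CBS reduction.
5. 11 ⇐ epiafzelechin by benzylation, C8 bromination, C6 formylation and Claisen–Schmidt condensation.

Key step: step 9

## Route

Step 1
Reactants: 1 (−)-epiafzelechin; 2 benzyl bromide
Product: 3 (2R,3R)-5,7-bis(benzyloxy)-2-[4-(benzyloxy)phenyl]chroman-3-ol
Conditions: BnBr (3.3 equiv), K2CO3, DMF, 0 °C to rt
Reagents that add atoms: benzyl bromide, BrCc1ccccc1
Why: Williamson etherification under carbonate base should cap only the three phenols and leave the secondary 3-OH and both stereocentres untouched.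

Step 2
Reactants: 3; 2 benzyl bromide
Product: 4 (2R,3R)-3,5,7-tris(benzyloxy)-2-[4-(benzyloxy)phenyl]chromane
Conditions: NaH, BnBr, Bu4NI (cat.), THF/DMF, 0 °C to rt
Reagents that add atoms: benzyl bromide, BrCc1ccccc1
Why: Williamson etherification of the sodium alkoxide should protect the 3-OH against the Vilsmeier reagent of step 4; with the 4'-phenol capped, C2 can no longer epimerise under base.

Step 3
Reactants: 4; 5 N-bromosuccinimide
Product: 6 (2R,3R)-3,5,7-tris(benzyloxy)-2-[4-(benzyloxy)phenyl]-8-bromochromane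
Conditions: NBS (1.0 equiv), CH2Cl2, −78 °C to rt
Reagents that add atoms: N-bromosuccinimide, O=C1CCC(=O)N1Br
Why: Electrophilic aromatic bromination of per-O-benzyl flavan-3-ols is C8-selective, so it should install a removable blocking group and leave C6 as the only free nucleophilic ring position.

Step 4
Reactants: 6; 7 N,N-dimethylformamide
Product: 9 (2R,3R)-3,5,7-tris(benzyloxy)-2-[4-(benzyloxy)phenyl]-8-bromochromane-6-carbaldehyde (ArL–CHO), via iminium salt 8 (not isolated)
Conditions: POCl3, DMF, ClCH2CH2Cl, 0 to 60 °C; then H2O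
Reagents that add atoms: N,N-dimethylformamide, CN(C)C=O; water, O
Why: Vilsmeier–Haack formylation should occur at C6, the only unsubstituted position of the ring and one activated by two ortho benzyloxy groups, and the iminium salt is hydrolysed on work-up.

Step 5
Reactants: 9; 10 1-[4-(benzyloxy)phenyl]ethan-1-one
Product: 11 (E)-1-[4-(benzyloxy)phenyl]-3-ArL-prop-2-en-1-one
Conditions: KOH (cat.), EtOH/THF, rt
Reagents that add atoms: 1-[4-(benzyloxy)phenyl]ethan-1-one, CC(=O)c1ccc(OCc2ccccc2)cc1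
Why: Claisen–Schmidt condensation of a non-enolisable aldehyde with an aryl methyl ketone should give the (E)-enone by E1cB dehydration, with no epimerisable centre in the substrate.

Step 6
Reactants: 11; 12 [4-(tert-butyldimethylsilyloxy)phenyl]boronic acid
Product: 13 (3S)-1-[4-(benzyloxy)phenyl]-3-[4-(tert-butyldimethylsilyloxy)phenyl]-3-ArL-propan-1-one
Conditions: [RhCl(C2H4)2]2 (3 mol %), chiral diene Ph-bod* (enantiomer for Re-face attack at C-β), Et3N, dioxane/H2O 10:1, 50 °C
Reagents that add atoms: [4-(tert-butyldimethylsilyloxy)phenyl]boronic acid, CC(C)(C)[Si](C)(C)Oc1ccc(B(O)O)cc1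
Why: Hayashi–Miyaura Rh-catalysed asymmetric 1,4-addition should deliver the aryl group under ligand control to the Re face of C-β, setting the diaryl methine (future upper C4) as S, while the hindered C8 bromide is inert to Rh(I).

Step 7
Reactants: 13
Product: 14 (1S,3S)-1-[4-(benzyloxy)phenyl]-3-[4-(tert-butyldimethylsilyloxy)phenyl]-3-ArL-propan-1-ol
Conditions: (R)-Me-CBS (20 mol %), BH3·SMe2, THF, −20 °C; MeOH quench
Reagents that add atoms: none
Why: Corey–Bakshi–Shibata reduction of an aryl alkyl ketone with the (R)-catalyst should give the (S)-carbinol (future upper C2) under reagent control, with aryl as the large group and the remote C3 centre playing no role.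

Step 8
Reactants: 14; 15 tert-butyldimethylsilyl triflate
Product: 17 4-[(1S,3S)-3-[4-(benzyloxy)phenyl]-3-(tert-butyldimethylsilyloxy)-1-ArL-propyl]phenol, via bis-silyl ether 16 (not isolated)
Conditions: TBSOTf, 2,6-lutidine, CH2Cl2, 0 °C; then K2CO3, MeOH, rt
Reagents that add atoms: tert-butyldimethylsilyl triflate, CC(C)(C)[Si](C)(C)OS(=O)(=O)C(F)(F)F
Why: Silylation of the secondary alcohol followed by carbonate methanolysis, which cleaves aryl silyl ethers far faster than alkyl ones, should leave exactly one free phenol and a masked C2 oxygen.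

Step 9
Reactants: 17
Product: 21 (2S,4S)-2-[4-(benzyloxy)phenyl]-4-ArL-chroman-7-ol, via quinol methyl ether 18 (not isolated), via free-alcohol dienone 19 (not isolated), via oxa-Michael adduct 20 (not isolated)
Conditions: PhI(OAc)2 (1.1 equiv), MeOH, 0 °C; concentrate; HF·pyridine, THF, 0 °C to rt, NaHCO3 wash; then TFA (10 mol %), CH2Cl2, 0 °C
Reagents that add atoms: none
Why: Proposed new method: PhI(OAc)2 oxidises the single free phenol of 17 and methanol is captured at the para carbon (future C4a) to give quinol ether 18, which reverses the polarity of the ring so that the former meta carbon (future C8a) becomes the β-carbon of a cross-conjugated dienone; HF·pyridine then frees the C2 hydroxyl (19), which adds to that carbon to give 20, and acid ionises the doubly allylic C4a–OMe of the derived dienol and removes the C8a proton (net loss of MeOH) to restore the arene. The closest known reaction types are the PhI(OAc)2/MeOH dearomatisation of p-alkylphenols, the intramolecular oxa-Michael addition of 4-(3-hydroxypropyl)cyclohexadienones and the dearomatisation–Michael–eliminative rearomatisation sequence used for meta-functionalisation of phenols and anilines with carbon nucleophiles; the telescoped oxygen version that ends in a chroman is the untested part. The one ring closed is the upper pyran, by 6-exo-trig conjugate addition that forms the O1–C8a bond. No lasting stereocentre is formed: the C4a and C8a centres of 20 vanish on aromatisation (so either diastereotopic β-carbon may be attacked), and C2 and C4 keep the configurations set in steps 7 and 6 because no bond to them is made or broken. The step needs oxidation of one phenol only, secured by the benzyl ethers on all others, and capture of the phenoxenium ion by methanol instead of the tethered oxygen (which would give the five-membered ipso spiro-ether and then the wrong 6-hydroxy isomer by dienone–phenol shift), secured by keeping the C2 oxygen silylated until after the oxidation. The C8 bromide and the fully substituted lower A ring shut off Friedel–Crafts side reactions, and cyclisation is run under buffered HF before the stronger acid is added so that dienone–phenol rearrangement of 19 cannot compete.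

Step 10
Reactants: 21
Product: 22 (2R,3R)-6-[(2S,4S)-7-hydroxy-2-(4-hydroxyphenyl)chroman-4-yl]-2-(4-hydroxyphenyl)chromane-3,5,7-triol (CNP0167324.1)
Conditions: H2 (1 atm), Pd(OH)2/C, Et3N, THF/MeOH 1:1, rt
Reagents that add atoms: none
Why: Catalytic hydrogenolysis should remove the five benzyl ethers and the aryl bromide (HBr taken up by Et3N) in one operation, the standard end-game for benzyl/8-bromo-protected oligoflavans, without touching the cyclic benzylic C2–O1 bonds or any stereocentre.

## Compound list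

1 | (−)-epiafzelechin, (2R,3R)-2-(4-hydroxyphenyl)chromane-3,5,7-triol | c1c(O)cc2c(c1O)C[C@@H](O)[C@@H](c1ccc(O)cc1)O2 | starting material
2 | benzyl bromide | BrCc1ccccc1 | starting material
3 | (2R,3R)-5,7-bis(benzyloxy)-2-[4-(benzyloxy)phenyl]chroman-3-ol | c1c(OCc5ccccc5)cc2c(c1OCc5ccccc5)C[C@@H](O)[C@@H](c3ccc(OCc5ccccc5)cc3)O2 | intermediate
4 | (2R,3R)-3,5,7-tris(benzyloxy)-2-[4-(benzyloxy)phenyl]chromane | c1c(OCc5ccccc5)cc2c(c1OCc5ccccc5)C[C@@H](OCc5ccccc5)[C@@H](c3ccc(OCc5ccccc5)cc3)O2 | intermediate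
5 | N-bromosuccinimide | O=C1CCC(=O)N1Br | starting material
6 | (2R,3R)-3,5,7-tris(benzyloxy)-2-[4-(benzyloxy)phenyl]-8-bromochromane (ArL–H) | c1c(OCc5ccccc5)c(Br)c2c(c1OCc5ccccc5)C[C@@H](OCc5ccccc5)[C@@H](c3ccc(OCc5ccccc5)cc3)O2 | intermediate
7 | N,N-dimethylformamide | CN(C)C=O | starting material
8 | N,N-dimethyl-1-ArL-methaniminium chloride | C[N+](C)=Cc1c(OCc5ccccc5)c(Br)c2c(c1OCc5ccccc5)C[C@@H](OCc5ccccc5)[C@@H](c3ccc(OCc5ccccc5)cc3)O2.[Cl-] | intermediate (not isolated)
9 | (2R,3R)-3,5,7-tris(benzyloxy)-2-[4-(benzyloxy)phenyl]-8-bromochromane-6-carbaldehyde | O=Cc1c(OCc5ccccc5)c(Br)c2c(c1OCc5ccccc5)C[C@@H](OCc5ccccc5)[C@@H](c3ccc(OCc5ccccc5)cc3)O2 | intermediate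
10 | 1-[4-(benzyloxy)phenyl]ethan-1-one | CC(=O)c1ccc(OCc2ccccc2)cc1 | starting material
11 | (E)-1-[4-(benzyloxy)phenyl]-3-ArL-prop-2-en-1-one | O=C(/C=C/c1c(OCc5ccccc5)c(Br)c2c(c1OCc5ccccc5)C[C@@H](OCc5ccccc5)[C@@H](c3ccc(OCc5ccccc5)cc3)O2)c1ccc(OCc5ccccc5)cc1 | intermediate
12 | [4-(tert-butyldimethylsilyloxy)phenyl]boronic acid | CC(C)(C)[Si](C)(C)Oc1ccc(B(O)O)cc1 | starting material
13 | (3S)-1-[4-(benzyloxy)phenyl]-3-[4-(tert-butyldimethylsilyloxy)phenyl]-3-ArL-propan-1-one | O=C(C[C@H](c1c(OCc5ccccc5)c(Br)c2c(c1OCc5ccccc5)C[C@@H](OCc5ccccc5)[C@@H](c3ccc(OCc5ccccc5)cc3)O2)c1ccc(O[Si](C)(C)C(C)(C)C)cc1)c1ccc(OCc5ccccc5)cc1 | intermediate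
14 | (1S,3S)-1-[4-(benzyloxy)phenyl]-3-[4-(tert-butyldimethylsilyloxy)phenyl]-3-ArL-propan-1-ol | O[C@@H](C[C@H](c1c(OCc5ccccc5)c(Br)c2c(c1OCc5ccccc5)C[C@@H](OCc5ccccc5)[C@@H](c3ccc(OCc5ccccc5)cc3)O2)c1ccc(O[Si](C)(C)C(C)(C)C)cc1)c1ccc(OCc5ccccc5)cc1 | intermediate
15 | tert-butyldimethylsilyl trifluoromethanesulfonate | CC(C)(C)[Si](C)(C)OS(=O)(=O)C(F)(F)F | starting material
16 | bis-TBS ether of 14 (alkyl and aryl silyl ether, 1S,3S) | CC(C)(C)[Si](C)(C)O[C@@H](C[C@H](c1c(OCc5ccccc5)c(Br)c2c(c1OCc5ccccc5)C[C@@H](OCc5ccccc5)[C@@H](c3ccc(OCc5ccccc5)cc3)O2)c1ccc(O[Si](C)(C)C(C)(C)C)cc1)c1ccc(OCc5ccccc5)cc1 | intermediate (not isolated)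
17 | 4-[(1S,3S)-3-[4-(benzyloxy)phenyl]-3-(tert-butyldimethylsilyloxy)-1-ArL-propyl]phenol | CC(C)(C)[Si](C)(C)O[C@@H](C[C@H](c1c(OCc5ccccc5)c(Br)c2c(c1OCc5ccccc5)C[C@@H](OCc5ccccc5)[C@@H](c3ccc(OCc5ccccc5)cc3)O2)c1ccc(O)cc1)c1ccc(OCc5ccccc5)cc1 | intermediate
18 | 4-[(1R,3S)-3-[4-(benzyloxy)phenyl]-3-(tert-butyldimethylsilyloxy)-1-ArL-propyl]-4-methoxycyclohexa-2,5-dien-1-one (same spatial arrangement as 17; the descriptor at C1 changes only because the quaternary C–O carbon outranks ArL) | CC(C)(C)[Si](C)(C)O[C@@H](C[C@H](c1c(OCc5ccccc5)c(Br)c2c(c1OCc5ccccc5)C[C@@H](OCc5ccccc5)[C@@H](c3ccc(OCc5ccccc5)cc3)O2)C1(OC)C=CC(=O)C=C1)c1ccc(OCc5ccccc5)cc1 | intermediate (not isolated)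
19 | 4-[(1R,3S)-3-[4-(benzyloxy)phenyl]-3-hydroxy-1-ArL-propyl]-4-methoxycyclohexa-2,5-dien-1-one | O[C@@H](C[C@H](c1c(OCc5ccccc5)c(Br)c2c(c1OCc5ccccc5)C[C@@H](OCc5ccccc5)[C@@H](c3ccc(OCc5ccccc5)cc3)O2)C1(OC)C=CC(=O)C=C1)c1ccc(OCc5ccccc5)cc1 | intermediate (not isolated)
20 | (2S,4R)-2-[4-(benzyloxy)phenyl]-4-ArL-4a-methoxy-2,3,4,4a,8,8a-hexahydro-7H-chromen-7-one, cis ring fusion (C4a–OMe and C8a–H cis; one of the two cis-fused diastereomers drawn, both converge on 21) | C(c1ccccc1)Oc1ccc([C@@H]2C[C@H](c6c(OCc9ccccc9)c(Br)c7c(c6OCc9ccccc9)C[C@@H](OCc9ccccc9)[C@@H](c8ccc(OCc9ccccc9)cc8)O7)[C@@]3(OC)C=CC(=O)C[C@H]3O2)cc1 | intermediate (not isolated)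
21 | (2S,4S)-2-[4-(benzyloxy)phenyl]-4-ArL-chroman-7-ol | C(c1ccccc1)Oc1ccc([C@@H]2C[C@H](c6c(OCc9ccccc9)c(Br)c7c(c6OCc9ccccc9)C[C@@H](OCc9ccccc9)[C@@H](c8ccc(OCc9ccccc9)cc8)O7)c3ccc(O)cc3O2)cc1 | intermediate
22 | (2R,3R)-6-[(2S,4S)-7-hydroxy-2-(4-hydroxyphenyl)chroman-4-yl]-2-(4-hydroxyphenyl)chromane-3,5,7-triol (CNP0167324.1) | Oc1ccc([C@@H]2C[C@H](c3c(O)cc4c(c3O)C[C@@H](O)[C@@H](c3ccc(O)cc3)O4)c3ccc(O)cc3O2)cc1 | target

## Step count and risks

Total steps: 10. Longest linear sequence: 10 steps (from 1).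

**Step 9 (proposed new method).** What may go wrong: the phenoxenium ion may lose the doubly benzylic C4 proton to give a p-quinone methide instead of capturing methanol, which would scramble C4; or the oxa-Michael adduct may revert and undergo dienone–phenol shift instead of eliminating methanol. Fallback, setting out from enone 11 and returning at target 22, with the aryl C–O bond made by known copper catalysis: Rh-catalysed 1,4-addition of commercial (4-benzyloxy-2-bromophenyl)boronic acid (OB(O)c1ccc(OCc2ccccc2)cc1Br) under the step-6 conditions should give the bromo ketone F1. (R)-Me-CBS/BH3·SMe2 should reduce it to the bromo alcohol F2. CuI/1,10-phenanthroline, Cs2CO3, toluene, 110 °C should then close the pyran by intramolecular Ullmann etherification with retention at the carbinol carbon, the mono-ortho-substituted bromide reacting in preference to the di-ortho-alkoxy C8 bromide, to give the hexabenzyl chroman F3. Hydrogenolysis under the step-10 conditions should convert F3 into 22.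

**Step 6.** What may go wrong: slow carbometalation of the hindered, electron-rich β-aryl enone with competing protodeboronation, or poor facial selectivity. Fallback, setting out from aldehyde 9 and returning at ketone 13, with auxiliary control: Doebner condensation with malonic acid (pyridine, piperidine, 90 °C) should give the (E)-acrylic acid F4. Activation with pivaloyl chloride/Et3N and acylation of lithiated (4R)-4-phenyl-1,3-oxazolidin-2-one should give the N-enoyl imide F5. Addition of 4-(tert-butyldimethylsilyloxy)phenylmagnesium bromide/CuBr·SMe2 (THF, −40 °C) to the Mg-chelated syn-s-cis imide, anti to the 4-phenyl group (the Re face of C-β), should give the adduct F6. Me(MeO)NH·HCl/AlMe3 should give the Weinreb amide F7 with release of the auxiliary, and 4-(benzyloxy)phenylmagnesium bromide should then return 13.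

**Step 4.** What may go wrong: sluggish substitution at the doubly flanked C6 position of the bromo-deactivated ring, with acid-induced loss of benzyl ethers or C2 epimerisation at the temperature needed. Fallback, setting out from bromide 6 and returning at aldehyde 9, with the carbon introduced through an organometallic: iodination with N-iodosuccinimide/TFA (cat.) at the only free ring position should give the 8-bromo-6-iodo compound F8. Iodine-selective exchange with iPrMgCl·LiCl (THF, −20 °C) and quenching with DMF should return 9.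

## Further compounds

F1 | step 9 | (3R)-1-[4-(benzyloxy)phenyl]-3-[4-(benzyloxy)-2-bromophenyl]-3-ArL-propan-1-one (same spatial arrangement as 13; descriptor R because the brominated ring outranks ArL) | O=C(C[C@H](c1c(OCc5ccccc5)c(Br)c2c(c1OCc5ccccc5)C[C@@H](OCc5ccccc5)[C@@H](c3ccc(OCc5ccccc5)cc3)O2)c1ccc(OCc5ccccc5)cc1Br)c1ccc(OCc5ccccc5)cc1
F2 | step 9 | (1S,3R)-1-[4-(benzyloxy)phenyl]-3-[4-(benzyloxy)-2-bromophenyl]-3-ArL-propan-1-ol | O[C@@H](C[C@H](c1c(OCc5ccccc5)c(Br)c2c(c1OCc5ccccc5)C[C@@H](OCc5ccccc5)[C@@H](c3ccc(OCc5ccccc5)cc3)O2)c1ccc(OCc5ccccc5)cc1Br)c1ccc(OCc5ccccc5)cc1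
F3 | step 9 | (2S,4S)-7-(benzyloxy)-2-[4-(benzyloxy)phenyl]-4-ArL-chromane | C(c1ccccc1)Oc1ccc([C@@H]2C[C@H](c6c(OCc9ccccc9)c(Br)c7c(c6OCc9ccccc9)C[C@@H](OCc9ccccc9)[C@@H](c8ccc(OCc9ccccc9)cc8)O7)c3ccc(OCc9ccccc9)cc3O2)cc1
F4 | step 6 | (E)-3-ArL-prop-2-enoic acid | O=C(O)/C=C/c1c(OCc5ccccc5)c(Br)c2c(c1OCc5ccccc5)C[C@@H](OCc5ccccc5)[C@@H](c3ccc(OCc5ccccc5)cc3)O2
F5 | step 6 | (4R)-3-[(E)-3-ArL-prop-2-enoyl]-4-phenyl-1,3-oxazolidin-2-one | O=C(/C=C/c1c(OCc5ccccc5)c(Br)c2c(c1OCc5ccccc5)C[C@@H](OCc5ccccc5)[C@@H](c3ccc(OCc5ccccc5)cc3)O2)N1[C@H](c2ccccc2)COC1=O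
F6 | step 6 | (4R)-3-[(3S)-3-[4-(tert-butyldimethylsilyloxy)phenyl]-3-ArL-propanoyl]-4-phenyl-1,3-oxazolidin-2-one | O=C(C[C@H](c1c(OCc5ccccc5)c(Br)c2c(c1OCc5ccccc5)C[C@@H](OCc5ccccc5)[C@@H](c3ccc(OCc5ccccc5)cc3)O2)c1ccc(O[Si](C)(C)C(C)(C)C)cc1)N1[C@H](c2ccccc2)COC1=O
F7 | step 6 | (3S)-3-[4-(tert-butyldimethylsilyloxy)phenyl]-N-methoxy-N-methyl-3-ArL-propanamide | CON(C)C(=O)C[C@H](c1c(OCc5ccccc5)c(Br)c2c(c1OCc5ccccc5)C[C@@H](OCc5ccccc5)[C@@H](c3ccc(OCc5ccccc5)cc3)O2)c1ccc(O[Si](C)(C)C(C)(C)C)cc1
F8 | step 4 | (2R,3R)-3,5,7-tris(benzyloxy)-2-[4-(benzyloxy)phenyl]-8-bromo-6-iodochromane | Ic1c(OCc5ccccc5)c(Br)c2c(c1OCc5ccccc5)C[C@@H](OCc5ccccc5)[C@@H](c3ccc(OCc5ccccc5)cc3)O2
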